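(All runs stem from a simulated flask with constants of no real substance; scatter was added.)

At 15.0 min the beta run had made 16.4% of product, and it took until 80.0 min to reach 51.8%. Two chemists at the board read that slowing differently, and the difference matters for the new flask.

| flask | substrate | coupling partner | free catalyst | remark |
|---|---|---|---|---|
| eta | 0.050 M | 0.055 M | 0.12 mM | run made earlier |
| delta | 0.050 M | 0.055 M | 0.19 mM | run made earlier |
| beta | 0.025 M | 0.055 M | 0.25 mM | run made earlier |
| flask | 0.050 M | 0.0550 M | 0.25 mM |  |

| run | time / min | product / % |
|---|---|---|
| eta | 6.00 | 2.8 |
| eta | 8.00 | 2.8 |
| eta | 12.0 | 4.2 |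
| eta | 20.0 | 7.5 |
| eta | 30.0 | 10.0 |
| eta | 50.0 | 15.4 |
| eta | 80.0 | 22.6 |
| delta | 10.0 | 5.7 |
| delta | 20.0 | 11.6 |
| delta | 30.0 | 15.0 |
| delta | 40.0 | 19.3 |
| delta | 50.0 | 22.8 |
| delta | 60.0 | 25.9 |
| delta | 80.0 | 30.3 |
| beta | 15.0 | 16.4 |
| beta | 30.0 | 28.4 |
| beta | 40.0 | 34.0 |
| beta | 60.0 | 44.3 |
| beta | 80.0 | 51.8 |

(each reading ± 0.5 percentage points)

- what has gone from substrate into another species counts as reacted, even if it can come back
- no earlier run changes the charge of coupling partner; that part of a forecast is a guess

* factor on the rate of making product when 50% of the substrate are converted if coupling partner is charged twice over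
* factor on the rate when 50% of the substrate are converted if free catalyst is charged at 0.050 mM instead

Both reckon with one number, 0.909 for the flask, which I call the exchange: substrate charge over partner charge, the fraction of the partner charge spent per fraction of the substrate charge made into product, one partner going into each product. The substrate is the limiting reagent, its charge being smaller than the partner's.

The first chemist puts the whole 50% through the exchange, which leaves 54.5% of the partner charge. Doubling the charge then raises the partner present by a factor of 2.83, which is the rate factor at first order, against 1 at zero order. The forecast is this side's number: 2.2 for doubling and 0.2 for the lower catalyst charge, with the caution “The runs cannot separate partner loss from product build-up”.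

The second chemist, whose side I take, applies the exchange to product and not to reacted substrate, since reacted substrate counts whatever has left it, even if it can come back. In the beta run the exchange is 0.455, so at 80.0 min the partner still stands at 76.5% of its charge while the rate has fallen. My reckoning for the flask therefore takes the partner left as one minus the exchange times the product, not times the reacted substrate: any reacted substrate that has not become product leaves the partner above 54.5% and the first-order factor below 2.83.

The simulation gives 1.63 and 0.257. The first of these lies between 1 and 2.83, a range that both views allow, so the two must be parted by the partner left in the flask.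

    catalyst intermediate B ⇌ free catalyst + product (K = 0.0210 M, k = 0.436 s⁻¹)
    substrate + catalyst intermediate A → catalyst intermediate B (k = 2.91 M⁻¹ s⁻¹)
    coupling partner + free catalyst ⇌ catalyst intermediate A (K = 35.0 M⁻¹, k = 0.876 M⁻¹ s⁻¹)
    substrate ⇌ dormant form (K = 0.980, k = 2.67 × 10⁻⁴ s⁻¹)

At 0.500 h the flask holds 19.1% of product, so the exchange gives 82.6% of partner left. The table shows 82.4%, above the first chemist's 54.5%, while 27.0% of the substrate charge sits as dormant form, which spends no partner. Take that turning away and the apparent order in partner at 50% conversion goes from 0.79 to 1.6. The first view gets its region late: at 10.0 h the flask has dormant form down to 8.55%, product at 83.5%, and partner at 23.8%.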